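**Assumption:** the target has no stereocentres, so "single enantiomer" is read as the single all-E isomer (seven E double bonds); all-E-geranylgeraniol is taken as a commercial terpene alcohol.

## Retrosynthetic overview

1. Menaquinone-8 comes from menaquinol-8, which comes from the octaprenyl ester of 1,4-dihydroxy-3-methyl-2-naphthoic acid by a Pd-mediated O-to-C prenyl shift with loss of CO2 (the decarboxylative prenylation of the MenA enzyme).
2. The naphthoate ring comes from a sulfonylphthalide anion and octaprenyl crotonate: acyl-anion Michael addition gives a masked o-succinylbenzoate, which closes by Dieckmann condensation (the MenD/MenB logic). The crotonate supplies C2, C3 and the 2-methyl group.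
3. Octaprenol comes from two molecules of geranylgeraniol: the allylic sulfone of one is alkylated by the ω-bromide of the other, then desulfonylated.
4. Ring order: a temporary phthalide lactone first (step 8), then the quinonoid carbocycle (step 9), the only ring made that stays; the benzo ring is bought.

## Route

**Step 1**
Reactants: 1 all-E-geranylgeraniol, (2E,6E,10E)-3,7,11,15-tetramethylhexadeca-2,6,10,14-tetraen-1-ol
Product: 2 all-E-geranylgeranyl acetate
Conditions: Ac2O, pyridine, DMAP (cat.), CH2Cl2, 0 °C to rt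
Reagents that add atoms: acetic anhydride, CC(=O)OC(C)=O
Why: DMAP-catalysed O-acylation masks the C1 hydroxyl and deactivates the 2,3-double bond towards the next oxidation, with no change at any double bond.

**Step 2**
Reactants: 2 all-E-geranylgeranyl acetate
Product: 3 (2E,6E,10E,14E)-16-hydroxy-3,7,11,15-tetramethylhexadeca-2,6,10,14-tetraen-1-yl acetate
Conditions: SeO2 (0.2 equiv), t-BuOOH (70 % aq., 3 equiv), salicylic acid (0.1 equiv), CH2Cl2, rt; stopped at partial conversion, 2 recycled
Reagents that add atoms: tert-butyl hydroperoxide, CC(C)(C)OO (terminal oxidant; its oxygen is relayed to carbon by the catalyst selenium dioxide, O=[Se]=O)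
Why: The Sharpless catalytic SeO2 allylic oxidation (ene reaction, then [2,3]-shift) attacks the most electron-rich and least hindered terminal alkene at its (E)-methyl group, which creates the 14E double bond, the seventh E bond of the future chain.

**Step 3**
Reactants: 3 (2E,6E,10E,14E)-16-hydroxy-3,7,11,15-tetramethylhexadeca-2,6,10,14-tetraen-1-yl acetate
Product: 4 (2E,6E,10E,14E)-16-bromo-3,7,11,15-tetramethylhexadeca-2,6,10,14-tetraen-1-yl acetate
Conditions: CBr4, PPh3, CH2Cl2, 0 °C; used at once
Reagents that add atoms: carbon tetrabromide, BrC(Br)(Br)Br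
Why: Appel bromination of a primary allylic alcohol proceeds by SN2 on the alkoxyphosphonium ion without allylic shift or E/Z change and leaves the acetate untouched.

**Step 4**
Reactants: 1 all-E-geranylgeraniol; 5 sodium benzenesulfinate
Product: 7 all-E-geranylgeranyl phenyl sulfone, via geranylgeranyl chloride 6 (not isolated)
Conditions: MsCl, LiCl, 2,4,6-collidine, DMF, 0 °C; then 5, rt
Reagents that add atoms: lithium chloride, [Li+].[Cl-] (the Cl of intermediate 6 only; it is lost again on the way to 7)
Why: Collington–Meyers chlorination (mesylate displaced by chloride without allylic transposition), followed in the same DMF pot by SN2 S-alkylation of the sulfinate, gives the allylic sulfone with the 2E bond intact.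

**Step 5**
Reactants: 7 all-E-geranylgeranyl phenyl sulfone; 4 (2E,6E,10E,14E)-16-bromo-3,7,11,15-tetramethylhexadeca-2,6,10,14-tetraen-1-yl acetate
Product: 8 (2E,6E,10E,14E,18E,22E,26E)-3,7,11,15,19,23,27,31-octamethyl-17-(phenylsulfonyl)dotriaconta-2,6,10,14,18,22,26,30-octaen-1-yl acetate (racemic at C17)
Conditions: n-BuLi (1.05 equiv on 7), THF, −78 °C; then 4, −78 to −40 °C
Reagents that add atoms: none
Why: Biellmann/Julia-type α-alkylation of the lithiated allylic sulfone by SN2 at the primary allylic bromide joins the two C20 halves head-to-tail; the sulfonyl-bearing carbon is a racemic throwaway stereocentre, and the acetate survives at −78 °C.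

**Step 6**
Reactants: 8 the C40 sulfone acetate
Product: 9 all-E-octaprenol, (2E,6E,10E,14E,18E,22E,26E)-3,7,11,15,19,23,27,31-octamethyldotriaconta-2,6,10,14,18,22,26,30-octaen-1-ol
Conditions: LiEt3BH (5 equiv), PdCl2(dppp) (5 mol %), THF, 0 °C to rt; aqueous work-up
Reagents that add atoms: none
Why: Pd-catalysed hydride desulfonylation of the allylic sulfone (π-allylpalladium hydride, hydride delivered to the less substituted terminus) removes sulfur without double-bond shift or E/Z loss and erases the stereocentre, while the excess hydride reduces off the acetate.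

**Step 7**
Reactants: 9 all-E-octaprenol; 10 (E,E)-crotonic anhydride
Product: 11 all-E-octaprenyl (E)-but-2-enoate (octaprenyl crotonate)
Conditions: pyridine, DMAP (cat.), CH2Cl2, 0 °C to rt
Reagents that add atoms: none
Why: DMAP-catalysed acylation by the anhydride avoids the acid chloride/Et3N combination, so no vinylketene forms and the ester stays the conjugated (E)-crotonate.

**Step 8**
Reactants: 12 2-formylbenzoic acid; 5 sodium benzenesulfinate
Product: 13 3-(phenylsulfonyl)isobenzofuran-1(3H)-one (3-(phenylsulfonyl)phthalide, racemic)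
Conditions: AcOH, 80 °C
Reagents that add atoms: none
Why: The ring-chain tautomer 3-hydroxyphthalide ionises in hot acetic acid to a phthalidyl cation that the sulfinate captures at sulfur (oxocarbenium substitution); the new stereocentre is racemic and is destroyed in step 9.

**Step 9**
Reactants: 13 3-(phenylsulfonyl)phthalide; 11 all-E-octaprenyl (E)-but-2-enoate
Product: 15 all-E-octaprenyl 1,4-dihydroxy-3-methyl-2-naphthoate, via Michael adduct 14 (not isolated)
Conditions: LiOt-Bu (3 equiv), THF, −78 °C; then 11, −78 °C to rt, then 40 °C, Ar; cold aq. NH4Cl/HCl quench, degassed work-up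
Reagents that add atoms: none
Why: In this Hauser–Kraus annulation the sulfonyl-stabilised phthalide anion (a masked aroyl anion, the counterpart of the thiamine-bound acyl anion of MenD) adds 1,4 to the crotonate to give the masked o-succinylbenzoate 14, whose ester enolate closes the ring by Dieckmann condensation on the lactone carbonyl (the MenB step); loss of sulfinate and enolisation then give the hydroquinone and erase the stereocentres of 14.

**Step 10**
Reactants: 15 all-E-octaprenyl 1,4-dihydroxy-3-methyl-2-naphthoate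
Product: 18 menaquinone-8, via dienone acid 16 (not isolated), via menaquinol-8 17 (not isolated)
Conditions: Pd(PPh3)4 (5 mol %), degassed toluene, 25 to 45 °C, Ar; then Ag2O, Et2O, rt
Reagents that add atoms: none
Why: Proposed new method: Pd(0) ionises the allylic ester to a tight ion pair of the π-(octaprenyl)palladium cation and the electron-rich hydroquinone carboxylate, whose enol carbon C2 (the α-carbon of a cyclic β-keto acid in its enol form) attacks the unhindered primary allyl terminus to give dienone acid 16, which loses CO2 irreversibly with rearomatisation to menaquinol 17 (O-allylation is reversible under Pd(0), and fast ion-pair collapse in toluene should keep the 2'E geometry), after which Ag2O oxidises 17 to the quinone; the closest known reaction types are the Tsuji–Saegusa decarboxylative allylation of allyl β-keto esters and electrophilic ipso-substitution with decarboxylation of hydroxynaphthoic acids.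

## Compound list

1 | all-E-geranylgeraniol, (2E,6E,10E)-3,7,11,15-tetramethylhexadeca-2,6,10,14-tetraen-1-ol | CC(C)=CCC/C(C)=C/CC/C(C)=C/CC/C(C)=C/CO | starting material
2 | all-E-geranylgeranyl acetate | CC(C)=CCC/C(C)=C/CC/C(C)=C/CC/C(C)=C/COC(C)=O | intermediate
3 | (2E,6E,10E,14E)-16-hydroxy-3,7,11,15-tetramethylhexadeca-2,6,10,14-tetraen-1-yl acetate | OC/C(C)=C/CC/C(C)=C/CC/C(C)=C/CC/C(C)=C/COC(C)=O | intermediate
4 | (2E,6E,10E,14E)-16-bromo-3,7,11,15-tetramethylhexadeca-2,6,10,14-tetraen-1-yl acetate | BrC/C(C)=C/CC/C(C)=C/CC/C(C)=C/CC/C(C)=C/COC(C)=O | intermediate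
5 | sodium benzenesulfinate | [Na+].[O-]S(=O)c1ccccc1 | starting material
6 | all-E-geranylgeranyl chloride (formed in situ in step 4) | CC(C)=CCC/C(C)=C/CC/C(C)=C/CC/C(C)=C/CCl | intermediate
7 | all-E-geranylgeranyl phenyl sulfone | CC(C)=CCC/C(C)=C/CC/C(C)=C/CC/C(C)=C/CS(=O)(=O)c1ccccc1 | intermediate
8 | (2E,6E,10E,14E,18E,22E,26E)-3,7,11,15,19,23,27,31-octamethyl-17-(phenylsulfonyl)dotriaconta-2,6,10,14,18,22,26,30-octaen-1-yl acetate, racemic at C17 | CC(C)=CCC/C(C)=C/CC/C(C)=C/CC/C(C)=C/C(S(=O)(=O)c1ccccc1)C/C(C)=C/CC/C(C)=C/CC/C(C)=C/CC/C(C)=C/COC(C)=O | intermediate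
9 | all-E-octaprenol | CC(C)=CCC/C(C)=C/CC/C(C)=C/CC/C(C)=C/CC/C(C)=C/CC/C(C)=C/CC/C(C)=C/CC/C(C)=C/CO | intermediate
10 | (E,E)-crotonic anhydride | C/C=C/C(=O)OC(=O)/C=C/C | starting material
11 | all-E-octaprenyl (E)-but-2-enoate | CC(C)=CCC/C(C)=C/CC/C(C)=C/CC/C(C)=C/CC/C(C)=C/CC/C(C)=C/CC/C(C)=C/CC/C(C)=C/COC(=O)/C=C/C | intermediate
12 | 2-formylbenzoic acid | O=Cc1ccccc1C(=O)O | starting material
13 | 3-(phenylsulfonyl)isobenzofuran-1(3H)-one, racemic | O=C1OC(S(=O)(=O)c2ccccc2)c2ccccc12 | intermediate
14 | Michael adduct, all-E-octaprenyl 3-[3-oxo-1-(phenylsulfonyl)-1,3-dihydroisobenzofuran-1-yl]butanoate, mixture of diastereomers (formed in situ in step 9) | CC(C)=CCC/C(C)=C/CC/C(C)=C/CC/C(C)=C/CC/C(C)=C/CC/C(C)=C/CC/C(C)=C/CC/C(C)=C/COC(=O)CC(C)C1(S(=O)(=O)c2ccccc2)OC(=O)c2ccccc12 | intermediate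
15 | all-E-octaprenyl 1,4-dihydroxy-3-methyl-2-naphthoate | CC(C)=CCC/C(C)=C/CC/C(C)=C/CC/C(C)=C/CC/C(C)=C/CC/C(C)=C/CC/C(C)=C/CC/C(C)=C/COC(=O)c1c(C)c(O)c2ccccc2c1O | intermediate
16 | dienone acid, 4-hydroxy-3-methyl-2-(all-E-octaprenyl)-1-oxo-1,2-dihydronaphthalene-2-carboxylic acid, racemic (formed in situ in step 10) | CC(C)=CCC/C(C)=C/CC/C(C)=C/CC/C(C)=C/CC/C(C)=C/CC/C(C)=C/CC/C(C)=C/CC/C(C)=C/CC1(C(=O)O)C(=O)c2ccccc2C(O)=C1C | intermediate
17 | menaquinol-8, 2-methyl-3-(all-E-octaprenyl)naphthalene-1,4-diol (formed in situ in step 10) | CC(C)=CCC/C(C)=C/CC/C(C)=C/CC/C(C)=C/CC/C(C)=C/CC/C(C)=C/CC/C(C)=C/CC/C(C)=C/Cc1c(C)c(O)c2ccccc2c1O | intermediate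
18 | menaquinone-8, 2-methyl-3-(all-E-octaprenyl)naphthalene-1,4-dione | CC(C)=CCC/C(C)=C/CC/C(C)=C/CC/C(C)=C/CC/C(C)=C/CC/C(C)=C/CC/C(C)=C/CC/C(C)=C/CC1=C(C)C(=O)c2ccccc2C1=O | target

## Summary

Total step count: 10.
Longest linear sequence: 8 steps (1, 2, 3, 5, 6, 7, 9, 10).

## Steps most likely to fail and fallbacks

**Step 10 (Pd-mediated decarboxylative prenyl shift).** This is untested chemistry. The risks are O-allylation at the 4-hydroxyl, attack at the tertiary allyl terminus and partial loss of the 2'E geometry. The fallback sets out from 13 and 9 and comes back at 17; it gives up the carboxyl before the prenylation. Compound 13 is annulated as in step 9, but with commercial tert-butyl (E)-crotonate, to give tert-butyl 1,4-dihydroxy-3-methyl-2-naphthoate F1. Trifluoroacetic acid in CH2Cl2, then gentle warming, cleaves the tert-butyl ester and decarboxylates the β-keto acid to 2-methylnaphthalene-1,4-diol (menadiol) F2. BF3·OEt2-catalysed Friedel–Crafts allylation of F2 with octaprenol 9 (dioxane, 50 °C) gives menaquinol-8 17, which is oxidised with Ag2O as in step 10. About 10 % of the 2'Z isomer is expected and must be removed on AgNO3-impregnated silica.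

**Step 9 (annulation with the C40 crotonate).** The lipophilic ester may react sluggishly, or the crotonate may be deprotonated at the γ-position by the excess base. The fallback sets out from 13 and 9 and comes back at 15; it builds the ring on a simple ester and attaches the chain afterwards. Compound 13 and commercial methyl (E)-crotonate (LiOt-Bu, THF) give methyl 1,4-dihydroxy-3-methyl-2-naphthoate F3. LiOH in degassed aqueous THF, then cold acidification, gives 1,4-dihydroxy-3-methyl-2-naphthoic acid F4. Octaprenol 9 is converted with PBr3 (Et2O, −10 °C) into all-E-octaprenyl bromide F5. The carboxylate of F4 (KHCO3, DMF, rt; the phenols stay protonated) is O-alkylated by F5 to give 15.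

**Step 2 (SeO2 oxidation of one of four similar alkenes).** Yields of such terminal oxidations are typically modest, with over-oxidation to the enal and attack at internal allylic positions. The fallback sets out from 2 and comes back at 3; it replaces the C–H oxidation by terminal-selective alkene chemistry. NBS in aqueous THF at 0 °C, which is selective for the terminal double bond of such polyenes, gives the racemic bromohydrin (2E,6E,10E)-14-bromo-15-hydroxy-3,7,11,15-tetramethylhexadeca-2,6,10-trien-1-yl acetate F6. DBU closes it to the racemic epoxide (2E,6E,10E)-13-(3,3-dimethyloxiran-2-yl)-3,7,11-trimethyltrideca-2,6,10-trien-1-yl acetate F7. Periodic acid in THF/Et2O cleaves the epoxide to the aldehyde (2E,6E,10E)-3,7,11-trimethyl-14-oxotetradeca-2,6,10-trien-1-yl acetate F8. E-selective Wittig olefination of F8 with the stabilised ylide 2-(triphenylphosphoranylidene)propanal gives the enal (2E,6E,10E,14E)-3,7,11,15-tetramethyl-16-oxohexadeca-2,6,10,14-tetraen-1-yl acetate F9, and NaBH4 (EtOH, 0 °C) reduces it to 3.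

## Further compounds

F1 | step 10 | tert-butyl 1,4-dihydroxy-3-methyl-2-naphthoate | CC(C)(C)OC(=O)c1c(C)c(O)c2ccccc2c1O
F2 | step 10 | 2-methylnaphthalene-1,4-diol (menadiol) | Cc1cc(O)c2ccccc2c1O
F3 | step 9 | methyl 1,4-dihydroxy-3-methyl-2-naphthoate | COC(=O)c1c(C)c(O)c2ccccc2c1O
F4 | step 9 | 1,4-dihydroxy-3-methyl-2-naphthoic acid | OC(=O)c1c(C)c(O)c2ccccc2c1O
F5 | step 9 | all-E-octaprenyl bromide | CC(C)=CCC/C(C)=C/CC/C(C)=C/CC/C(C)=C/CC/C(C)=C/CC/C(C)=C/CC/C(C)=C/CC/C(C)=C/CBr
F6 | step 2 | (2E,6E,10E)-14-bromo-15-hydroxy-3,7,11,15-tetramethylhexadeca-2,6,10-trien-1-yl acetate, racemic | CC(C)(O)C(Br)CC/C(C)=C/CC/C(C)=C/CC/C(C)=C/COC(C)=O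
F7 | step 2 | (2E,6E,10E)-13-(3,3-dimethyloxiran-2-yl)-3,7,11-trimethyltrideca-2,6,10-trien-1-yl acetate, racemic | CC1(C)OC1CC/C(C)=C/CC/C(C)=C/CC/C(C)=C/COC(C)=O
F8 | step 2 | (2E,6E,10E)-3,7,11-trimethyl-14-oxotetradeca-2,6,10-trien-1-yl acetate | O=CCC/C(C)=C/CC/C(C)=C/CC/C(C)=C/COC(C)=O
F9 | step 2 | (2E,6E,10E,14E)-3,7,11,15-tetramethyl-16-oxohexadeca-2,6,10,14-tetraen-1-yl acetate | O=C/C(C)=C/CC/C(C)=C/CC/C(C)=C/CC/C(C)=C/COC(C)=O
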